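The product in amber climbs ever more slowly, yet at 20.0 h it amounts to 0.132 M against 0.80 M of partner charged. Product formation has therefore not used up the partner. I suspect the partner fades by some other route.

the same everywhere: left-handed substrate 0.20 M; right-handed substrate 0.20 M
- green: partner 0.80 M; racemization catalyst 10 mM; the very flask that is asked about, followed so far
- amber: partner 0.80 M; racemization catalyst 5 mM; run made earlier
- flask: partner 0.800 M; racemization catalyst 10 mM; time 30 h
- green (time / h: left-handed product / %, right-handed product / %): 0.667: 4, 3; 1.00: 3, 2; 1.50: 4, 2; 2.50: 10, 2; 4.00: 12, 4; 6.00: 13, 4; 10.0: 19, 7
- amber (time / h: left-handed product / %, right-handed product / %): 1.50: 6, 2; 2.50: 10, 4; 4.00: 11, 4; 6.00: 13, 4; 10.0: 16, 9; 15.0: 22, 8; 20.0: 24, 9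

(each reading ± 1.5 percentage points)
- partner is single-handed; left-handed substrate and right-handed substrate are mirror images of each other, charged as a racemate, each of them at the stated concentration
- an excess is below zero if the other one leads
- the handed part of partner does not stay in what it makes, so the products of the two hands are mirror images too
1. left-handed product and right-handed product together, in percent of the left-handed substrate and right-handed substrate charged together, at 30 h
2. excess of left-handed product over right-handed product in the product at 30 h
3. whether the exchange between left-handed substrate and right-handed substrate keeps pace with the reaction: how far the product's excess at 30 h gets from its value without exchange to its value with instant exchange (above 80 % keeps pace, below 20 % hardly takes part, else lags behind)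

Green and amber track each other, with 26.0 % and 25.0 % at 10.0 h, so I let amber's longer run stand in for green. I reckon with the fraction of substrate left, as for a first-order decay:

reach = −ln(fraction of substrate left)

Amber's readings give 0.288, 0.357 and 0.400 at 10.0 h, 15.0 h and 20.0 h.

From below: I take product to stay made, so the total at 20.0 h, less two standard deviations of a sum of two readings, gives 28.8 %.

From above: reach holding its last pace until 30 h gives 38.6 %.

Tightened: the last gain was 0.635 of the one before. Letting the gains keep shrinking so gives

reach at 30 h = 0.446, product 36.0 %.

If the partner fades at first order, substrate decays pseudo-first-order and, at a fixed hour, reach scales with the partner charged. So I carry the pull, reach per molar of partner charged: 0.557 M⁻¹.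

The forecast gives 37 % (32 % to 43 %), excess 46 % and keeps pace, reading that “Both hands slow down”; its 37 % lies inside my wide bracket but above the tightened top.

The flask gives 31.4 %, excess 42.8 %, and exchange keeps pace, at 88 % of the way. The product lies within the bracket, below my tightened top and above the floor. At 30.0 h the partner, charged at more than the two substrates together yet the first to run out, stands at 1.3 % of its charge, while left-handed substrate stands at 69 %. The fraction left then gives a pull of 0.471 M⁻¹, less than my 0.557 M⁻¹.

    partner + left-handed substrate → left-handed product (k = 2.80 × 10⁻⁵ M⁻¹ s⁻¹)
    partner + right-handed substrate → right-handed product (k = 1.10 × 10⁻⁵ M⁻¹ s⁻¹)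
    left-handed substrate + racemization catalyst ⇌ right-handed substrate + racemization catalyst, rate k3*[racemization catalyst]*[left-handed substrate] forward; the back reaction follows from the equilibrium constant (k = 0.0180 M⁻¹ s⁻¹)
    partner + racemization catalyst → spent catalyst (k = 1.80 × 10⁻⁵ M⁻¹ s⁻¹)
    partner → decomposition product (k = 8.30 × 10⁻⁸ s⁻¹)
    partner → decomposed reagent (k = 3.40 × 10⁻⁵ s⁻¹)

In the same flask with 2.0 M of partner, that pull gives a reach of 0.942, hence 61.0 % product. The computed result is 62.0 %.

The readings were generated by integration for an exercise.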